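**Retrosynthetic overview**

1. Neocryptomerin 20 comes from hydrogenolysis of tetrabenzyl ether 19. 19 comes from acid cyclodehydration of bis(1,3-diketone) 18, which closes both pyranone rings (O1–C2 of the 7-methoxyflavone and O1''–C2'' of the second flavone) in one operation. The four benzene rings are bought.
2. 18 comes from bis-ester 17 by a two-directional Baker–Venkataraman rearrangement that forms C2–C3 and C2''–C3''.
3. Feature: the ether oxygen joins C4' of ring B (C1'–C6', bonded to C2) to C6'' of ring A'' (C4a''–C8a'', bonded to C4''). The central diaryl ether 14 is therefore both a benzoic acid (its carboxyl carbon becomes C2) and an o-aroyloxyacetophenone (its acetyl becomes C4''/C3'').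
4. 17 comes from acid 14 and phenol 16. 14 comes from 3,4,5-trihydroxybenzaldehyde 1 by dibenzylation around a free 4-OH, Chan–Lam arylation, Baeyer–Villiger oxidation to the phenol, ortho-iodination, aroylation and Stille acetylation.

Key step: step 12

Remark: the target has no stereocentre and the diaryl ether axis rotates freely, so it is one achiral compound and no step has to control configuration. Diketones are drawn as the diketo tautomers.

**Route**

Step 1
Reactants: 1 3,4,5-trihydroxybenzaldehyde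
Product: 2 3,5-dihydroxy-4-(prop-2-en-1-yloxy)benzaldehyde
Conditions: allyl bromide (1.05 equiv), NaHCO3, DMF, 40 °C, N2
Reagents that add atoms: allyl bromide, C=CCBr
Why: Williamson etherification in which hydrogencarbonate forms only the phenoxide of the 4-OH, which is para to the formyl group and by far the most acidic.

Step 2
Reactants: 2 3,5-dihydroxy-4-(prop-2-en-1-yloxy)benzaldehyde
Product: 3 3,5-bis(benzyloxy)-4-(prop-2-en-1-yloxy)benzaldehyde
Conditions: BnBr (2.4 equiv), K2CO3, DMF, rt to 50 °C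
Reagents that add atoms: benzyl bromide, BrCc1ccccc1
Why: Williamson etherification of the two remaining phenols, with the allyl ether and the non-enolisable aldehyde inert to carbonate.

Step 3
Reactants: 3 3,5-bis(benzyloxy)-4-(prop-2-en-1-yloxy)benzaldehyde
Product: 4 3,5-bis(benzyloxy)-4-hydroxybenzaldehyde
Conditions: Pd(PPh3)4 (3 mol%), morpholine (5 equiv), THF, rt
Reagents that add atoms: none
Why: Pd(0)-catalysed allyl transfer to morpholine (Tsuji–Trost deallylation), in which the para-formyl phenoxide is a good leaving group and benzyl ethers do not ionise.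

Step 4
Reactants: 4 3,5-bis(benzyloxy)-4-hydroxybenzaldehyde; 5 [4-(tert-butoxycarbonyl)phenyl]boronic acid
Product: 6 tert-butyl 4-[2,6-bis(benzyloxy)-4-formylphenoxy]benzoate
Conditions: Cu(OAc)2 (1.5 equiv), pyridine (5 equiv), 4 Å MS, CH2Cl2, air, rt
Reagents that add atoms: none
Why: Chan–Lam–Evans oxidative C–O coupling, which runs at room temperature, accepts di-ortho-substituted acidic phenols and leaves the aldehyde and tert-butyl ester untouched.

Step 5
Reactants: 6 tert-butyl 4-[2,6-bis(benzyloxy)-4-formylphenoxy]benzoate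
Product: 8 tert-butyl 4-[2,6-bis(benzyloxy)-4-hydroxyphenoxy]benzoate, via aryl formate 7 (not isolated)
Conditions: mCPBA (1.6 equiv), CH2Cl2, 0 °C to rt; then K2CO3 (cat.), MeOH–THF, 0 °C
Reagents that add atoms: mCPBA, O=C(OO)c1cccc(Cl)c1
Why: Baeyer–Villiger (Dakin-type) oxidation in which the trioxygenated ring, with the aryloxy oxygen para to the carbonyl, should migrate in preference to hydride, followed by mild methanolysis of the formate that spares the tert-butyl ester.

Step 6
Reactants: 8 tert-butyl 4-[2,6-bis(benzyloxy)-4-hydroxyphenoxy]benzoate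
Product: 9 tert-butyl 4-[2,6-bis(benzyloxy)-4-hydroxy-3-iodophenoxy]benzoate
Conditions: NIS (1.0 equiv), MeCN, −10 to 0 °C, dark
Reagents that add atoms: N-iodosuccinimide, O=C1CCC(=O)N1I
Why: Electrophilic aromatic iodination ortho to the free phenol, where the two open positions are equivalent and far more activated than any position on the benzoate or benzyl rings, so one equivalent should give a single monoiodide.

Step 7
Reactants: 9 tert-butyl 4-[2,6-bis(benzyloxy)-4-hydroxy-3-iodophenoxy]benzoate; 10 4-(benzyloxy)benzoyl chloride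
Product: 11 tert-butyl 4-{2,6-bis(benzyloxy)-4-[4-(benzyloxy)benzoyloxy]-3-iodophenoxy}benzoate
Conditions: Et3N (2 equiv), DMAP (0.1 equiv), CH2Cl2, 0 °C to rt
Reagents that add atoms: none
Why: DMAP-catalysed O-acylation (nucleophilic acyl substitution) of the only nucleophile present, a phenol that is not yet hydrogen-bonded to a ketone.

Step 8
Reactants: 11 tert-butyl 4-{2,6-bis(benzyloxy)-4-[4-(benzyloxy)benzoyloxy]-3-iodophenoxy}benzoate
Product: 13 tert-butyl 4-{3-acetyl-2,6-bis(benzyloxy)-4-[4-(benzyloxy)benzoyloxy]phenoxy}benzoate, via 1-ethoxyvinyl arene 12 (not isolated)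
Conditions: tributyl(1-ethoxyvinyl)stannane (1.5 equiv), Pd(PPh3)4 (5 mol%), CuI (10 mol%), toluene, 100 °C; then 1 M HCl, THF, rt
Reagents that add atoms: tributyl(1-ethoxyvinyl)stannane, CCOC(=C)[Sn](CCCC)(CCCC)CCCC; water, O
Why: Stille coupling with an acetyl-anion equivalent followed by enol ether hydrolysis installs the acetyl group under neutral conditions, sparing the aryl ester, benzyl ethers and tert-butyl ester that a Lewis-acid Friedel–Crafts or Fries acetylation would endanger.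

Step 9
Reactants: 13 tert-butyl 4-{3-acetyl-2,6-bis(benzyloxy)-4-[4-(benzyloxy)benzoyloxy]phenoxy}benzoate
Product: 14 4-{3-acetyl-2,6-bis(benzyloxy)-4-[4-(benzyloxy)benzoyloxy]phenoxy}benzoic acid
Conditions: TFA–CH2Cl2 (1:4), 0 °C to rt
Reagents that add atoms: none
Why: Acidolysis of the tert-butyl ester with loss of isobutene, under which the aryl ester, the ketone and the benzyl aryl ethers should be stable.

Step 10
Reactants: 15 1-(2,6-dihydroxy-4-methoxyphenyl)ethanone (2',6'-dihydroxy-4'-methoxyacetophenone)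
Product: 16 1-[2-(benzyloxy)-6-hydroxy-4-methoxyphenyl]ethanone
Conditions: BnBr (1.05 equiv), K2CO3 (1.2 equiv), acetone, reflux
Reagents that add atoms: benzyl bromide, BrCc1ccccc1
Why: Williamson etherification of a symmetric diol, which stops at the monoether because the remaining OH is locked in a strong hydrogen bond to the acetyl carbonyl.

Step 11
Reactants: 14 4-{3-acetyl-2,6-bis(benzyloxy)-4-[4-(benzyloxy)benzoyloxy]phenoxy}benzoic acid; 16 1-[2-(benzyloxy)-6-hydroxy-4-methoxyphenyl]ethanone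
Product: 17 2-acetyl-3-(benzyloxy)-5-methoxyphenyl 4-{3-acetyl-2,6-bis(benzyloxy)-4-[4-(benzyloxy)benzoyloxy]phenoxy}benzoate
Conditions: DCC (1.3 equiv), DMAP (0.3 equiv), CH2Cl2, 0 °C to rt
Reagents that add atoms: none
Why: Steglich esterification, in which DMAP carries the acyl group onto the hydrogen-bonded phenol and, with no phenoxide-forming base present, the existing aryl ester should not be transacylated.

Step 12
Reactants: 17 2-acetyl-3-(benzyloxy)-5-methoxyphenyl 4-{3-acetyl-2,6-bis(benzyloxy)-4-[4-(benzyloxy)benzoyloxy]phenoxy}benzoate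
Product: 18 1-[2-(benzyloxy)-6-hydroxy-4-methoxyphenyl]-3-{4-[2,6-bis(benzyloxy)-3-{3-[4-(benzyloxy)phenyl]-3-oxopropanoyl}-4-hydroxyphenoxy]phenyl}propane-1,3-dione
Conditions: LiHMDS (6 equiv), THF (0.01 M), −78 to −10 °C; AcOH quench
Reagents that add atoms: none
Why: LiHMDS forms both methyl-ketone enolates, each adds to the aroyl ester on the neighbouring ortho oxygen through a six-membered cyclic transition state, and the tetrahedral alkoxide collapses to a phenoxide and a 1,3-diketone that the excess base deprotonates, making each O-to-C aroyl shift irreversible. The closest known reaction is the Baker–Venkataraman rearrangement of o-aroyloxyacetophenones, here run at two sites of one molecule. The step forms C2–C3 and C2''–C3'' but closes no ring and creates no stereocentre; the pyranone rings are closed in step 13. The selectivity needed is that each enolate acylates on its own neighbouring ester and not on another molecule, which the ortho relationship, the low temperature and the high dilution should secure. Both esters are non-enolisable benzoates, so only the two acetyl groups can be deprotonated, and at least four equivalents of base are consumed by the two dianions. The benzyl ether on the second ortho oxygen of each acetophenone ring ensures that each diketone ends up with exactly one free ortho phenol.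

Step 13
Reactants: 18 1-[2-(benzyloxy)-6-hydroxy-4-methoxyphenyl]-3-{4-[2,6-bis(benzyloxy)-3-{3-[4-(benzyloxy)phenyl]-3-oxopropanoyl}-4-hydroxyphenoxy]phenyl}propane-1,3-dione
Product: 19 5-(benzyloxy)-2-[4-({5,7-bis(benzyloxy)-2-[4-(benzyloxy)phenyl]-4-oxo-4H-chromen-6-yl}oxy)phenyl]-7-methoxy-4H-chromen-4-one
Conditions: p-TsOH·H2O (0.3 equiv), toluene, 4 Å MS, 80 °C
Reagents that add atoms: none
Why: Acid-catalysed cyclodehydration (6-exo-trig attack of each free phenol on the aroyl carbonyl, then loss of water) closes O1–C2 and O1''–C2'' without regiochemical choice because each ring has only one free ortho hydroxyl.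

Step 14
Reactants: 19 5-(benzyloxy)-2-[4-({5,7-bis(benzyloxy)-2-[4-(benzyloxy)phenyl]-4-oxo-4H-chromen-6-yl}oxy)phenyl]-7-methoxy-4H-chromen-4-one
Product: 20 neocryptomerin
Conditions: H2 (1 atm), 10% Pd/C, THF–MeOH (1:1), rt
Reagents that add atoms: none
Why: Catalytic hydrogenolysis of the four benzyl aryl ethers, under which the aryl methyl ether, the diaryl ether and the chromone C2=C3 bonds should not be reduced at 1 atm and room temperature.

**Compound list**

1 | 3,4,5-trihydroxybenzaldehyde | O=Cc1cc(O)c(O)c(O)c1 | starting material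
2 | 3,5-dihydroxy-4-(prop-2-en-1-yloxy)benzaldehyde | O=Cc1cc(O)c(OCC=C)c(O)c1 | intermediate
3 | 3,5-bis(benzyloxy)-4-(prop-2-en-1-yloxy)benzaldehyde | O=Cc1cc(OCc2ccccc2)c(OCC=C)c(OCc2ccccc2)c1 | intermediate
4 | 3,5-bis(benzyloxy)-4-hydroxybenzaldehyde | O=Cc1cc(OCc2ccccc2)c(O)c(OCc2ccccc2)c1 | intermediate
5 | [4-(tert-butoxycarbonyl)phenyl]boronic acid | CC(C)(C)OC(=O)c1ccc(B(O)O)cc1 | starting material
6 | tert-butyl 4-[2,6-bis(benzyloxy)-4-formylphenoxy]benzoate | CC(C)(C)OC(=O)c1ccc(Oc2c(OCc3ccccc3)cc(C=O)cc2OCc2ccccc2)cc1 | intermediate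
7 | tert-butyl 4-[2,6-bis(benzyloxy)-4-(formyloxy)phenoxy]benzoate (aryl formate, not isolated) | CC(C)(C)OC(=O)c1ccc(Oc2c(OCc3ccccc3)cc(OC=O)cc2OCc2ccccc2)cc1 | intermediate
8 | tert-butyl 4-[2,6-bis(benzyloxy)-4-hydroxyphenoxy]benzoate | CC(C)(C)OC(=O)c1ccc(Oc2c(OCc3ccccc3)cc(O)cc2OCc2ccccc2)cc1 | intermediate
9 | tert-butyl 4-[2,6-bis(benzyloxy)-4-hydroxy-3-iodophenoxy]benzoate | CC(C)(C)OC(=O)c1ccc(Oc2c(OCc3ccccc3)cc(O)c(I)c2OCc2ccccc2)cc1 | intermediate
10 | 4-(benzyloxy)benzoyl chloride | O=C(Cl)c1ccc(OCc2ccccc2)cc1 | starting material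
11 | tert-butyl 4-{2,6-bis(benzyloxy)-4-[4-(benzyloxy)benzoyloxy]-3-iodophenoxy}benzoate | CC(C)(C)OC(=O)c1ccc(Oc2c(OCc3ccccc3)cc(OC(=O)c3ccc(OCc4ccccc4)cc3)c(I)c2OCc2ccccc2)cc1 | intermediate
12 | tert-butyl 4-{2,6-bis(benzyloxy)-4-[4-(benzyloxy)benzoyloxy]-3-(1-ethoxyethenyl)phenoxy}benzoate (not isolated) | CC(C)(C)OC(=O)c1ccc(Oc2c(OCc3ccccc3)cc(OC(=O)c3ccc(OCc4ccccc4)cc3)c(C(=C)OCC)c2OCc2ccccc2)cc1 | intermediate
13 | tert-butyl 4-{3-acetyl-2,6-bis(benzyloxy)-4-[4-(benzyloxy)benzoyloxy]phenoxy}benzoate | CC(C)(C)OC(=O)c1ccc(Oc2c(OCc3ccccc3)cc(OC(=O)c3ccc(OCc4ccccc4)cc3)c(C(C)=O)c2OCc2ccccc2)cc1 | intermediate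
14 | 4-{3-acetyl-2,6-bis(benzyloxy)-4-[4-(benzyloxy)benzoyloxy]phenoxy}benzoic acid | OC(=O)c1ccc(Oc2c(OCc3ccccc3)cc(OC(=O)c3ccc(OCc4ccccc4)cc3)c(C(C)=O)c2OCc2ccccc2)cc1 | intermediate
15 | 1-(2,6-dihydroxy-4-methoxyphenyl)ethanone | CC(=O)c1c(O)cc(OC)cc1O | starting material
16 | 1-[2-(benzyloxy)-6-hydroxy-4-methoxyphenyl]ethanone | CC(=O)c1c(OCc2ccccc2)cc(OC)cc1O | intermediate
17 | 2-acetyl-3-(benzyloxy)-5-methoxyphenyl 4-{3-acetyl-2,6-bis(benzyloxy)-4-[4-(benzyloxy)benzoyloxy]phenoxy}benzoate | CC(=O)c1c(OCc2ccccc2)cc(OC)cc1OC(=O)c1ccc(Oc2c(OCc3ccccc3)cc(OC(=O)c3ccc(OCc4ccccc4)cc3)c(C(C)=O)c2OCc2ccccc2)cc1 | intermediate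
18 | 1-[2-(benzyloxy)-6-hydroxy-4-methoxyphenyl]-3-{4-[2,6-bis(benzyloxy)-3-{3-[4-(benzyloxy)phenyl]-3-oxopropanoyl}-4-hydroxyphenoxy]phenyl}propane-1,3-dione | COc1cc(O)c(C(=O)CC(=O)c2ccc(Oc3c(OCc4ccccc4)cc(O)c(C(=O)CC(=O)c4ccc(OCc5ccccc5)cc4)c3OCc3ccccc3)cc2)c(OCc2ccccc2)c1 | intermediate
19 | 5-(benzyloxy)-2-[4-({5,7-bis(benzyloxy)-2-[4-(benzyloxy)phenyl]-4-oxo-4H-chromen-6-yl}oxy)phenyl]-7-methoxy-4H-chromen-4-one | COc1cc(OCc2ccccc2)c2c(=O)cc(-c3ccc(Oc4c(OCc5ccccc5)cc5oc(-c6ccc(OCc7ccccc7)cc6)cc(=O)c5c4OCc4ccccc4)cc3)oc2c1 | intermediate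
20 | neocryptomerin | COc1cc(O)c2c(=O)cc(-c3ccc(Oc4c(O)cc5oc(-c6ccc(O)cc6)cc(=O)c5c4O)cc3)oc2c1 | target

**Step count**

Total: 14 steps. Longest linear sequence: 13 steps (steps 1–9 and 11–14, from 1).

**Steps most likely to fail**

Step 12 (double aroyl migration). The second migration may stall after the first, or the long-lived phenoxides and enolates may scramble acyl groups between molecules, leaving mixtures of half-rearranged material. The fallback makes the two C–C bonds one after the other and sets out from 13, returning at 19. A single rearrangement of 13 (LiHMDS, THF, −78 to 0 °C) should give tert-butyl 4-[2,6-bis(benzyloxy)-3-{3-[4-(benzyloxy)phenyl]-3-oxopropanoyl}-4-hydroxyphenoxy]benzoate F1. TFA in CH2Cl2 should then close the first pyranone ring and cleave the tert-butyl ester together, giving 4-({5,7-bis(benzyloxy)-2-[4-(benzyloxy)phenyl]-4-oxo-4H-chromen-6-yl}oxy)benzoic acid F2. DCC/DMAP coupling with 16 should give 2-acetyl-3-(benzyloxy)-5-methoxyphenyl 4-({5,7-bis(benzyloxy)-2-[4-(benzyloxy)phenyl]-4-oxo-4H-chromen-6-yl}oxy)benzoate F3. A second single rearrangement (LiHMDS) should give 1-[2-(benzyloxy)-6-hydroxy-4-methoxyphenyl]-3-[4-({5,7-bis(benzyloxy)-2-[4-(benzyloxy)phenyl]-4-oxo-4H-chromen-6-yl}oxy)phenyl]propane-1,3-dione F4, and p-TsOH in toluene closes the second ring to 19.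

Step 5 (Baeyer–Villiger oxidation). The ester on the aryloxy ring weakens the para oxygen donor, so hydride migration may compete with aryl migration and over-oxidise the aldehyde to the carboxylic acid. The fallback oxidises before the aryl group is attached, setting out from 4 and returning at 8. A true Dakin oxidation of the para-hydroxybenzaldehyde 4 (H2O2, aq. NaOH, THF, 0 °C, N2, dithionite work-up) should give 2,6-bis(benzyloxy)benzene-1,4-diol F5. Silylation of the unhindered hydroxyl (TBSCl, imidazole, DMF, 0 °C) should give 2,6-bis(benzyloxy)-4-[(tert-butyldimethylsilyl)oxy]phenol F6. Chan–Lam coupling of the flanked hydroxyl with 5 should give tert-butyl 4-{2,6-bis(benzyloxy)-4-[(tert-butyldimethylsilyl)oxy]phenoxy}benzoate F7, and TBAF buffered with AcOH in THF releases 8.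

Step 8 (Stille acetylation). Oxidative addition at the di-ortho-substituted, electron-rich iodide may be slow, so that protodeiodination or loss of the aroyl ester at 100 °C overtakes coupling. The fallback builds the acetyl group from a formyl group without palladium, setting out from 8 and returning at 13. Ortho-formylation of 8 (MgCl2, Et3N, paraformaldehyde, MeCN, reflux) should give tert-butyl 4-[2,6-bis(benzyloxy)-3-formyl-4-hydroxyphenoxy]benzoate F8. MeMgBr (2.5 equiv, THF, −78 °C) should add to the aldehyde only and give racemic tert-butyl 4-[2,6-bis(benzyloxy)-4-hydroxy-3-(1-hydroxyethyl)phenoxy]benzoate F9. MnO2 in CH2Cl2 should oxidise the benzylic alcohol to tert-butyl 4-[3-acetyl-2,6-bis(benzyloxy)-4-hydroxyphenoxy]benzoate F10, and acylation with 10 (pyridine, DMAP) gives 13.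

**Further compounds**

F1 | step 12 | tert-butyl 4-[2,6-bis(benzyloxy)-3-{3-[4-(benzyloxy)phenyl]-3-oxopropanoyl}-4-hydroxyphenoxy]benzoate | CC(C)(C)OC(=O)c1ccc(Oc2c(OCc3ccccc3)cc(O)c(C(=O)CC(=O)c3ccc(OCc4ccccc4)cc3)c2OCc2ccccc2)cc1
F2 | step 12 | 4-({5,7-bis(benzyloxy)-2-[4-(benzyloxy)phenyl]-4-oxo-4H-chromen-6-yl}oxy)benzoic acid | OC(=O)c1ccc(Oc2c(OCc3ccccc3)cc3oc(-c4ccc(OCc5ccccc5)cc4)cc(=O)c3c2OCc2ccccc2)cc1
F3 | step 12 | 2-acetyl-3-(benzyloxy)-5-methoxyphenyl 4-({5,7-bis(benzyloxy)-2-[4-(benzyloxy)phenyl]-4-oxo-4H-chromen-6-yl}oxy)benzoate | CC(=O)c1c(OCc2ccccc2)cc(OC)cc1OC(=O)c1ccc(Oc2c(OCc3ccccc3)cc3oc(-c4ccc(OCc5ccccc5)cc4)cc(=O)c3c2OCc2ccccc2)cc1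
F4 | step 12 | 1-[2-(benzyloxy)-6-hydroxy-4-methoxyphenyl]-3-[4-({5,7-bis(benzyloxy)-2-[4-(benzyloxy)phenyl]-4-oxo-4H-chromen-6-yl}oxy)phenyl]propane-1,3-dione | COc1cc(O)c(C(=O)CC(=O)c2ccc(Oc3c(OCc4ccccc4)cc4oc(-c5ccc(OCc6ccccc6)cc5)cc(=O)c4c3OCc3ccccc3)cc2)c(OCc2ccccc2)c1
F5 | step 5 | 2,6-bis(benzyloxy)benzene-1,4-diol | Oc1cc(OCc2ccccc2)c(O)c(OCc2ccccc2)c1
F6 | step 5 | 2,6-bis(benzyloxy)-4-[(tert-butyldimethylsilyl)oxy]phenol | CC(C)(C)[Si](C)(C)Oc1cc(OCc2ccccc2)c(O)c(OCc2ccccc2)c1
F7 | step 5 | tert-butyl 4-{2,6-bis(benzyloxy)-4-[(tert-butyldimethylsilyl)oxy]phenoxy}benzoate | CC(C)(C)OC(=O)c1ccc(Oc2c(OCc3ccccc3)cc(O[Si](C)(C)C(C)(C)C)cc2OCc2ccccc2)cc1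
F8 | step 8 | tert-butyl 4-[2,6-bis(benzyloxy)-3-formyl-4-hydroxyphenoxy]benzoate | CC(C)(C)OC(=O)c1ccc(Oc2c(OCc3ccccc3)cc(O)c(C=O)c2OCc2ccccc2)cc1
F9 | step 8 | tert-butyl 4-[2,6-bis(benzyloxy)-4-hydroxy-3-(1-hydroxyethyl)phenoxy]benzoate (racemic) | CC(C)(C)OC(=O)c1ccc(Oc2c(OCc3ccccc3)cc(O)c(C(C)O)c2OCc2ccccc2)cc1
F10 | step 8 | tert-butyl 4-[3-acetyl-2,6-bis(benzyloxy)-4-hydroxyphenoxy]benzoate | CC(C)(C)OC(=O)c1ccc(Oc2c(OCc3ccccc3)cc(O)c(C(C)=O)c2OCc2ccccc2)cc1
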